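All runs are simulated from invented constants; scatter was added.

The closed, stirred vessel holds the same charge in Monday's, Thursday's and Sunday's, and these differ in their heating.

| setting | north-west | south-west | east | Monday's | Thursday's | Sunday's |
|---|---|---|---|---|---|---|
| starting material | 0.40 M | 0.40 M | 0.40 M | 0.40 M | 0.40 M | 0.40 M |
| reagent | 2.8 equiv | 4.4 equiv | 2 equiv | 2.00 equiv | 2.00 equiv | 2.00 equiv |
| second substrate | 1 equiv | 1 equiv | 2 equiv | 1.00 equiv | 1.00 equiv | 1.00 equiv |
| free catalyst | 0.087 mol% | 0.087 mol% | 0.087 mol% | 0.087 mol% | 0.087 mol% | 0.087 mol% |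
| temperature | 96 °C | 110 °C | 96 °C | 115 °C |  | 90 °C |
| remark | run made earlier | run made earlier | run made earlier |  | at 90 °C until 8.0 h, from then on at 115 °C |  |
| time |  |  |  | 15 h | 15 h | 15 h |

| run | time / h | target / % | starting material / % |
|---|---|---|---|
| north-west | 1.33 | 74.4 | 24.4 |
| north-west | 3.00 | 86.7 | 9.7 |
| north-west | 6.00 | 88.2 | 3.7 |
| north-west | 10.0 | 84.5 | 1.6 |
| north-west | 12.0 | 82.6 | 1.3 |
| north-west | 20.0 | 73.7 | 0.8 |
| north-west | 25.0 | 68.8 | 0.7 |
| south-west | 0.667 | 88.8 | 7.8 |
| south-west | 1.00 | 90.3 | 3.4 |
| south-west | 1.50 | 89.3 | 1.5 |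
| south-west | 2.50 | 84.9 | 0.4 |
| south-west | 4.00 | 78.0 | 0.1 |
| south-west | 6.00 | 70.4 | 0.3 |
| south-west | 10.0 | 62.7 | 0 |
| east | 5.00 | 72.2 | 21.9 |
| east | 10.0 | 71.6 | 17.9 |
| east | 12.0 | 70.3 | 15.9 |
| east | 20.0 | 63.3 | 15.2 |
| east | 25.0 | 59.8 | 14.3 |

(each reading ± 0.3 percentage points)

- the flask with the highest amount of target, in percent of the starting material charged ("all alike" if they lie within 1.5 percentage points) (Monday's / Thursday's / Sunday's / all alike)
- final target, as a percentage of the starting material charged, in Monday's
- final target, as a percentage of the starting material charged, in Thursday's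
- final target, as a percentage of the starting material charged, in Sunday's

Monday's looks nearly the same as the south-west run, at 115 °C against 110 °C, though with 2.00 equiv of reagent against 4.4 equiv. In the south-west run starting material reads 0.4% by 2.50 h, so from there on the fall of target shows its loss. The slope is the thing to watch. As a fraction of the charge, target falls by 0.0460 h⁻¹ around a mean of 81.5%, but later by 0.0193 h⁻¹ around 66.5%. The slope thus shrinks faster than target does, so the loss is heading for a level above zero.

Taking the slope as proportional to the distance from that level gives a constant of 0.180 h⁻¹ and a level read as 55.8%: the floor, the level of target at which its net loss stops (an apparent equilibrium level). The approach has a read half-life of 3.86 h. The south-west run stops at 62.7%, still above the floor.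

Monday's runs 15 h, longer than that half-life, so this reckoning puts it near the floor, not below. With that constant, read at 110 °C, Thursday's hot stretch is reckoned to close 71.5% of its distance, which places it close to Monday's. Sunday's is colder than the north-west run, which lost 14 percentage points in 13.0 h, so the reckoning places Sunday's first.

The forecast names Sunday's, with 48% for Monday's, 62% for Thursday's and 84% for Sunday's, noting of its loss rate “though the loss slows with time at 110 °C”. Its Monday's figure lies below the floor, and there the two part.

The simulation gives Sunday's as the highest, with 60.9%, 62.3% and 81.9% for Monday's, Thursday's and Sunday's.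

    2 free catalyst → spent catalyst (k = 250 M⁻¹ h⁻¹, Ea = 70.0 kJ mol⁻¹)
    starting material + reagent + free catalyst → free catalyst + target (k = 3000 M⁻² h⁻¹, Ea = 67.0 kJ mol⁻¹)
    target ⇌ isomer of the product (K = 2.50, k = 0.00900 h⁻¹, Ea = 128 kJ mol⁻¹, ΔH = −66.0 kJ mol⁻¹)
    second substrate + reagent + free catalyst → free catalyst + second product (k = 1300 M⁻² h⁻¹, Ea = 53.0 kJ mol⁻¹)
    (constants at 90 °C)

Monday's stands at 61.6% after 150 h, so its 60.9% is an end under thermodynamic control, 5.1 points above the floor read at 110 °C. Thursday's, hot for 1.81 read half-lives, drops from 81.8% at the change of temperature to 62.3%, which is 6.5 points above the same floor. The largest single effect in the gap of 21 points between Monday's and Sunday's is what the temperature does to the loss of target to isomer of the product: without that effect, Monday's ends 4.3 points above Sunday's.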